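**Retrosynthetic overview**
1. The target is 15-acetoxylabda-8,13E-dien-19-oic acid (4β-CO2H, 4α-Me, 5α-H, 10β-Me). The side chain is cut at C9–C11 (B-alkyl Suzuki–Miyaura coupling of a C8=C9 enol triflate with a C11–C15 borane); the C8 methyl comes from enolate methylation of a C9 ketone.
2. Ring A (C1–C5, C10) is cut at C4–C5. Enabling feature: the C19 carbonyl on C4 and the ring-fusion carbon C5 form an aldol retron, and C5 and C9 are the two ring-B neighbours of the quaternary C10. Both can therefore be ketones of an achiral, σ-symmetric 2-methylcyclohexane-1,3-dione that carries the C1–C4 chain on C10.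
3. A Cu–H reductive aldol desymmetrisation of this dione enoate closes ring A, sets C10 by catalysis and relays C4; the temporary C5–OH is then traded for 5α-H (dehydration to Δ5, hydrogenation anti to the two β-axial groups).
4. Ring order: ring B is bought intact (2-methylcyclohexane-1,3-dione); ring A is the only ring formed and is closed last.

Key step: step 3

Assumption: methyl 2-(triphenylphosphoranylidene)propanoate and (E)-3-methylpent-2-en-4-yn-1-ol are taken as catalogue compounds; the ligand enantiomer that leads to the (4aS) series in step 3 has to be identified by experiment.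

**Route**

Step 1
Reactants: 1 2-methylcyclohexane-1,3-dione; 2 acrolein
Product: 3 3-(1-methyl-2,6-dioxocyclohexyl)propanal
Conditions: H2O, rt
Reagents that add atoms: none
Why: Michael addition of the enolised 1,3-dione through C2 to acrolein proceeds without added base and builds the quaternary but still σ-symmetric C10, so no stereocentre has to be controlled.

Step 2
Reactants: 3 3-(1-methyl-2,6-dioxocyclohexyl)propanal; 4 methyl 2-(triphenylphosphoranylidene)propanoate
Product: 5 methyl (E)-2-methyl-5-(1-methyl-2,6-dioxocyclohexyl)pent-2-enoate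
Conditions: PhMe, rt → 40 °C
Reagents that add atoms: none
Why: Wittig olefination with the stabilised α-methyl ylide is selective for the aldehyde over the two ketones and gives the (E)-trisubstituted enoate that carries C4, its methyl and C19 at the final oxidation level.

Step 3
Reactants: 5 methyl (E)-2-methyl-5-(1-methyl-2,6-dioxocyclohexyl)pent-2-enoate
Product: 8 methyl (1S,4aS,8aR)-8a-hydroxy-1,4a-dimethyl-5-oxodecahydronaphthalene-1-carboxylate, via copper enolate 6 (not isolated), via phenylsilyl ether 7 (not isolated)
Conditions: Cu(OAc)2·H2O (5 mol %), chiral ferrocenyl bisphosphine of the Taniaphos type (5.5 mol %), PhSiH3 (1.2 equiv), PhMe, −40 → 0 °C; then aq. NH4F work-up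
Reagents that add atoms: none
Why: Proposed new method: a ligated Cu–H species transfers hydride to C3 of the enoate (conjugate reduction) to give the fully substituted copper ester enolate 6 at C4, which adds through a closed, Cu-bridged chair-like aldol transition state to one of the two enantiotopic ring ketones (C5) and is then silylated irreversibly by the silane (7), regenerating Cu–H. The closest known reaction type is the Cu–H/chiral-bisphosphine-catalysed domino reductive aldol cyclisation of α-unsubstituted enoates tethered to 2-methylcyclohexane-1,3-dione; new here is the α-methyl enoate, so that the aldol makes a quaternary carbon (C4) beside the carbinol carbon. Ring A is closed in a 6-(enolexo)-exo-trig aldol mode through the C4–C5 bond, and ring B is untouched. C10 becomes stereogenic by catalyst-controlled choice between the two carbonyls; C5–OH is forced cis to the C10 methyl because the enolate, tethered through C1–C3 to C10, can reach the carbonyl only axially from its own side (cis-fused ketol); C4 is set by the chelate, which holds the ester syn to the new alkoxide and so on the face of the C10 methyl, the C4 methyl going anti to the C–O bond. The step needs 1,4-hydride transfer to outrun hydrosilylation of the ketones and needs group selection between the carbonyls: the first is secured by the conjugated ester being the only π-system to which a soft phosphine–Cu–H adds rapidly at low temperature, the second by the mirror plane through C10 that makes the two ketones enantiotopic and thus distinguishable only by the chiral ligand.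

Step 4
Reactants: 8 methyl (1S,4aS,8aR)-8a-hydroxy-1,4a-dimethyl-5-oxodecahydronaphthalene-1-carboxylate
Product: 9 methyl (1S,4aS)-1,4a-dimethyl-5-oxo-1,2,3,4,4a,5,6,7-octahydronaphthalene-1-carboxylate
Conditions: SOCl2, pyridine, CH2Cl2, −20 → 0 °C
Reagents that add atoms: none
Why: Dehydration of the tertiary alcohol via its chlorosulfite (E1/E2 elimination) can only go towards C6, the sole neighbour that bears hydrogen, and a 1,2-shift from C4 or C10 is disfavoured because it would place the cation α to a carbonyl; no stereocentre is formed.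

Step 5
Reactants: 9 methyl (1S,4aS)-1,4a-dimethyl-5-oxo-1,2,3,4,4a,5,6,7-octahydronaphthalene-1-carboxylate
Product: 10 methyl (1S,4aS,8aR)-1,4a-dimethyl-5-oxodecahydronaphthalene-1-carboxylate
Conditions: H2 (5–20 bar), 10% Pd/C, EtOAc, rt
Reagents that add atoms: none
Why: Heterogeneous catalytic hydrogenation adds H2 syn from the α face, opposite the axial C10 methyl and the C4 ester that both cover the β face, so C5 receives its hydrogen trans to the angular methyl (trans-decalin), as in the hydrogenation of 4,4-disubstituted Δ5-steroids to 5α products.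

Step 6
Reactants: 10 methyl (1S,4aS,8aR)-1,4a-dimethyl-5-oxodecahydronaphthalene-1-carboxylate
Product: 12 methyl (1S,4aS,8aR)-1,4a,6-trimethyl-5-oxodecahydronaphthalene-1-carboxylate, via lithium enolate 11 (not isolated)
Conditions: LDA (1.1 equiv), THF, −78 °C; then MeI, −78 → −20 °C
Reagents that add atoms: iodomethane CI
Why: Kinetic enolate alkylation is regiospecific because the ketone can enolise only towards the CH2 group (the other α carbon is quaternary and the ester has no α hydrogen), and the configuration of the new methyl-bearing carbon is irrelevant because it becomes sp2 in step 7.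

Step 7
Reactants: 12 methyl (1S,4aS,8aR)-1,4a,6-trimethyl-5-oxodecahydronaphthalene-1-carboxylate
Product: 14 methyl (1S,4aS,8aR)-1,4a,6-trimethyl-5-(trifluoromethylsulfonyloxy)-1,2,3,4,4a,7,8,8a-octahydronaphthalene-1-carboxylate, via potassium enolate 13 (not isolated)
Conditions: KHMDS, THF, −78 → 0 °C; then PhNTf2
Reagents that add atoms: N-phenylbis(trifluoromethanesulfonimide) O=S(=O)(N(c1ccccc1)S(=O)(=O)C(F)(F)F)C(F)(F)F
Why: O-triflation of the only possible (tetrasubstituted) potassium enolate fixes the future C8=C9 double bond regiospecifically as an enol triflate.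

Step 8
Reactants: 15 (E)-3-methylpent-2-en-4-yn-1-ol
Product: 16 (E)-tert-butyldimethyl[(3-methylpent-2-en-4-yn-1-yl)oxy]silane
Conditions: TBSCl, imidazole, CH2Cl2, 0 °C → rt
Reagents that add atoms: tert-butyldimethylsilyl chloride CC(C)(C)[Si](C)(C)Cl
Why: Standard silylation of the primary allylic alcohol gives an ether that, unlike an allylic acetate, is not ionised by Pd(0) in step 10.

Step 9
Reactants: 16 (E)-tert-butyldimethyl[(3-methylpent-2-en-4-yn-1-yl)oxy]silane
Product: 17 (E)-tert-butyldimethyl[(3-methylpenta-2,4-dien-1-yl)oxy]silane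
Conditions: H2 (1 atm), Pd/CaCO3 (lead-poisoned), quinoline, hexane, rt
Reagents that add atoms: none
Why: Semihydrogenation of the terminal alkyne over poisoned palladium stops at the vinyl group and leaves the (E)-trisubstituted alkene untouched.

Step 10
Reactants: 14 methyl (1S,4aS,8aR)-1,4a,6-trimethyl-5-(trifluoromethylsulfonyloxy)-1,2,3,4,4a,7,8,8a-octahydronaphthalene-1-carboxylate; 17 (E)-tert-butyldimethyl[(3-methylpenta-2,4-dien-1-yl)oxy]silane
Product: 19 methyl (1S,4aS,8aR)-5-[(E)-5-(tert-butyldimethylsilyloxy)-3-methylpent-3-en-1-yl]-1,4a,6-trimethyl-1,2,3,4,4a,7,8,8a-octahydronaphthalene-1-carboxylate, via alkylborane 18 (not isolated)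
Conditions: 17, 9-BBN dimer, THF, 0 °C → rt; then 14, Pd(dppf)Cl2·CH2Cl2 (10 mol %), AsPh3, Cs2CO3, DMF/H2O, 50 °C
Reagents that add atoms: none
Why: In this B-alkyl Suzuki–Miyaura coupling 9-BBN hydroborates only the monosubstituted terminal alkene of the diene at its CH2 end, and the primary alkylborane is transferred to the enol triflate with retention of both double-bond positions and geometries.

Step 11
Reactants: 19 methyl (1S,4aS,8aR)-5-[(E)-5-(tert-butyldimethylsilyloxy)-3-methylpent-3-en-1-yl]-1,4a,6-trimethyl-1,2,3,4,4a,7,8,8a-octahydronaphthalene-1-carboxylate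
Product: 20 methyl (1S,4aS,8aR)-5-[(E)-5-hydroxy-3-methylpent-3-en-1-yl]-1,4a,6-trimethyl-1,2,3,4,4a,7,8,8a-octahydronaphthalene-1-carboxylate
Conditions: TBAF, THF, 0 °C → rt
Reagents that add atoms: none
Why: Fluoride-mediated desilylation frees the primary allylic alcohol without touching the hindered ester or the alkenes.

Step 12
Reactants: 20 methyl (1S,4aS,8aR)-5-[(E)-5-hydroxy-3-methylpent-3-en-1-yl]-1,4a,6-trimethyl-1,2,3,4,4a,7,8,8a-octahydronaphthalene-1-carboxylate
Product: 21 (1S,4aS,8aR)-5-[(E)-5-hydroxy-3-methylpent-3-en-1-yl]-1,4a,6-trimethyl-1,2,3,4,4a,7,8,8a-octahydronaphthalene-1-carboxylic acid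
Conditions: NaSEt, DMF, 90 °C; then aq. HCl to pH 3
Reagents that add atoms: none
Why: SN2 O-demethylation by thiolate at the methyl group (alkyl–oxygen cleavage) removes the axial neopentyl ester that resists acyl–oxygen saponification, and C4 is untouched because no bond to it is broken.

Step 13
Reactants: 21 (1S,4aS,8aR)-5-[(E)-5-hydroxy-3-methylpent-3-en-1-yl]-1,4a,6-trimethyl-1,2,3,4,4a,7,8,8a-octahydronaphthalene-1-carboxylic acid
Product: 22 (1S,4aS,8aR)-5-[(E)-5-acetoxy-3-methylpent-3-en-1-yl]-1,4a,6-trimethyl-1,2,3,4,4a,7,8,8a-octahydronaphthalene-1-carboxylic acid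
Conditions: Ac2O, pyridine, DMAP (cat.), CH2Cl2, 0 °C → rt; aq. NaHCO3, then pH 3 work-up
Reagents that add atoms: acetic anhydride CC(=O)OC(C)=O
Why: Acylation of the primary alcohol with acetic anhydride is far faster than any lasting reaction at the hindered tertiary carboxylic acid, whose mixed anhydride, if formed, is hydrolysed back on aqueous work-up.

**Compound list**
1 | 2-methylcyclohexane-1,3-dione | CC1C(=O)CCCC1=O | starting material
2 | acrolein | C=CC=O | starting material
3 | 3-(1-methyl-2,6-dioxocyclohexyl)propanal | CC1(CCC=O)C(=O)CCCC1=O | intermediate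
4 | methyl 2-(triphenylphosphoranylidene)propanoate | COC(=O)C(C)=P(c1ccccc1)(c1ccccc1)c1ccccc1 | starting material
5 | methyl (E)-2-methyl-5-(1-methyl-2,6-dioxocyclohexyl)pent-2-enoate | COC(=O)/C(C)=C/CCC1(C)C(=O)CCCC1=O | intermediate
6 | copper(I) ester enolate formed from 5 by hydride addition at C3 (enolate geometry not specified) | COC(O[Cu])=C(C)CCCC1(C)C(=O)CCCC1=O | intermediate
7 | phenylsilyl ether of 8 (O-silylated aldolate) | O=C1CCC[C@]2(O[SiH2]c3ccccc3)[C@@](C)(C(=O)OC)CCC[C@]12C | intermediate
8 | methyl (1S,4aS,8aR)-8a-hydroxy-1,4a-dimethyl-5-oxodecahydronaphthalene-1-carboxylate (cis-fused ketol; ester, OH and angular methyl all on the β face; labdane numbering 4β-CO2Me, 4α-Me, 5β-OH, 10β-Me, 9-oxo) | O=C1CCC[C@]2(O)[C@@](C)(C(=O)OC)CCC[C@]12C | intermediate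
9 | methyl (1S,4aS)-1,4a-dimethyl-5-oxo-1,2,3,4,4a,5,6,7-octahydronaphthalene-1-carboxylate (Δ5 in labdane numbering) | O=C1CCC=C2[C@@](C)(C(=O)OC)CCC[C@]12C | intermediate
10 | methyl (1S,4aS,8aR)-1,4a-dimethyl-5-oxodecahydronaphthalene-1-carboxylate (trans-fused; 5α-H) | O=C1CCC[C@H]2[C@@](C)(C(=O)OC)CCC[C@]12C | intermediate
11 | lithium enolate of 10 | [Li]OC1=CCC[C@H]2[C@@](C)(C(=O)OC)CCC[C@]12C | intermediate
12 | methyl (1S,4aS,8aR)-1,4a,6-trimethyl-5-oxodecahydronaphthalene-1-carboxylate (both C6 epimers) | O=C1C(C)CC[C@H]2[C@@](C)(C(=O)OC)CCC[C@]12C | intermediate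
13 | potassium enolate of 12 | [K]OC1=C(C)CC[C@H]2[C@@](C)(C(=O)OC)CCC[C@]12C | intermediate
14 | methyl (1S,4aS,8aR)-1,4a,6-trimethyl-5-(trifluoromethylsulfonyloxy)-1,2,3,4,4a,7,8,8a-octahydronaphthalene-1-carboxylate | O=S(=O)(OC1=C(C)CC[C@H]2[C@@](C)(C(=O)OC)CCC[C@]12C)C(F)(F)F | intermediate
15 | (E)-3-methylpent-2-en-4-yn-1-ol | OC/C=C(\C)C#C | starting material
16 | (E)-tert-butyldimethyl[(3-methylpent-2-en-4-yn-1-yl)oxy]silane | CC(C)(C)[Si](C)(C)OC/C=C(\C)C#C | intermediate
17 | (E)-tert-butyldimethyl[(3-methylpenta-2,4-dien-1-yl)oxy]silane | CC(C)(C)[Si](C)(C)OC/C=C(\C)C=C | intermediate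
18 | 9-[(E)-5-(tert-butyldimethylsilyloxy)-3-methylpent-3-en-1-yl]-9-borabicyclo[3.3.1]nonane | CC(C)(C)[Si](C)(C)OC/C=C(\C)CCB1C2CCCC1CCC2 | intermediate
19 | methyl (1S,4aS,8aR)-5-[(E)-5-(tert-butyldimethylsilyloxy)-3-methylpent-3-en-1-yl]-1,4a,6-trimethyl-1,2,3,4,4a,7,8,8a-octahydronaphthalene-1-carboxylate | CC(C)(C)[Si](C)(C)OC/C=C(\C)CCC1=C(C)CC[C@H]2[C@@](C)(C(=O)OC)CCC[C@]12C | intermediate
20 | methyl (1S,4aS,8aR)-5-[(E)-5-hydroxy-3-methylpent-3-en-1-yl]-1,4a,6-trimethyl-1,2,3,4,4a,7,8,8a-octahydronaphthalene-1-carboxylate | OC/C=C(\C)CCC1=C(C)CC[C@H]2[C@@](C)(C(=O)OC)CCC[C@]12C | intermediate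
21 | (1S,4aS,8aR)-5-[(E)-5-hydroxy-3-methylpent-3-en-1-yl]-1,4a,6-trimethyl-1,2,3,4,4a,7,8,8a-octahydronaphthalene-1-carboxylic acid | OC/C=C(\C)CCC1=C(C)CC[C@H]2[C@@](C)(C(=O)O)CCC[C@]12C | intermediate
22 | (1S,4aS,8aR)-5-[(E)-5-acetoxy-3-methylpent-3-en-1-yl]-1,4a,6-trimethyl-1,2,3,4,4a,7,8,8a-octahydronaphthalene-1-carboxylic acid | CC(=O)OC/C=C(\C)CCC1=C(C)CC[C@H]2[C@@](C)(C(=O)O)CCC[C@]12C | target

**Step count**
Total steps: 13. Longest linear sequence: 11 (steps 1–7 and 10–13; steps 8–9 prepare the side-chain diene).

**Steps most likely to fail, with fallbacks**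

Step 3 (proposed new method). What may go wrong: hydride transfer to the α-methyl enoate may be slow enough that hydrosilylation of a ring ketone competes; the fully substituted enolate may be protonated or silylated before it closes the congested C4–C5 bond; facial selectivity at C4 may be poor if the chelated transition state is not dominant; the ligand may not discriminate the two carbonyls well. The fallback uses the established α-unsubstituted version and sets C4 and C5 afterwards. It sets out from 3: Wittig olefination with methyl (triphenylphosphoranylidene)acetate gives methyl (E)-5-(1-methyl-2,6-dioxocyclohexyl)pent-2-enoate F1. The known Cu–H/chiral bisphosphine reductive aldol desymmetrisation of F1 gives methyl (1S,4aS,8aS)-8a-hydroxy-4a-methyl-5-oxodecahydronaphthalene-1-carboxylate F2 (ester cis to OH, OH cis to the angular methyl). SOCl2/pyridine removes water anti across C4–C5 to the conjugated ester methyl (4aS)-4a-methyl-5-oxo-2,3,4,4a,5,6,7,8-octahydronaphthalene-1-carboxylate F3. Ethylene glycol/TsOH in benzene protects the ketone as methyl (4aS)-5,5-(ethylenedioxy)-4a-methyl-2,3,4,4a,5,6,7,8-octahydronaphthalene-1-carboxylate F4. Birch-type reductive methylation (Li, NH3, t-BuOH, THF, −78 °C; then MeI) protonates C5 axially (trans-fusion) and methylates the C4 ester enolate from the α face, anti to the axial C10 methyl, to give methyl (1S,4aS,8aR)-5,5-(ethylenedioxy)-1,4a-dimethyldecahydronaphthalene-1-carboxylate F5. Aqueous HCl in THF frees the ketone, and the sequence comes back to the route at 10.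

Step 4. What may go wrong: activation of the very hindered tertiary alcohol may be slow, and ionisation may be diverted into chloride substitution or retro-aldol ring opening instead of clean elimination towards C6. The fallback removes the oxygen by a radical path and sets out from 8: acylation with methyl chlorooxoacetate (pyridine, DMAP, CH2Cl2) gives methyl (1S,4aS,8aR)-8a-(2-methoxy-2-oxoacetoxy)-1,4a-dimethyl-5-oxodecahydronaphthalene-1-carboxylate F6. Barton–McCombie-type deoxygenation of this tertiary oxalate (Bu3SnH, AIBN, PhMe, reflux) generates the planar C5 radical, which takes hydrogen from the tin hydride on the open α face. This gives 10 directly, so the route is rejoined at 10 and step 5 is not needed.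

Step 10. What may go wrong: oxidative addition and transmetalation at the tetrasubstituted triflate next to a quaternary carbon may be slow, so that hydrolysis of the triflate, protodeboronation or β-hydride elimination of the alkylpalladium take over. The fallback forms the C9–C11 bond by carbonyl addition and sets out from 12 and 18 (made from 17 as in step 10): iodinolysis of 18 (I2, NaOMe, MeOH/THF) gives (E)-tert-butyl[(5-iodo-3-methylpent-2-en-1-yl)oxy]dimethylsilane F7. Iodine–lithium exchange (t-BuLi, Et2O, −78 °C), transmetalation with CeCl3 and 1,2-addition to the ketone of 12 (the hindered ester is left alone) gives methyl (1S,4aS,8aR)-5-[(E)-5-(tert-butyldimethylsilyloxy)-3-methylpent-3-en-1-yl]-5-hydroxy-1,4a,6-trimethyldecahydronaphthalene-1-carboxylate F8. Dehydration (SOCl2, pyridine) towards the more substituted ring position, with mild acid equilibration of any exocyclic isomer, gives the tetrasubstituted C8=C9 alkene, and the route is rejoined at 19.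

Further compounds
F1 | step 3 | methyl (E)-5-(1-methyl-2,6-dioxocyclohexyl)pent-2-enoate | COC(=O)/C=C/CCC1(C)C(=O)CCCC1=O
F2 | step 3 | methyl (1S,4aS,8aS)-8a-hydroxy-4a-methyl-5-oxodecahydronaphthalene-1-carboxylate | O=C1CCC[C@]2(O)[C@@H](C(=O)OC)CCC[C@]12C
F3 | step 3 | methyl (4aS)-4a-methyl-5-oxo-2,3,4,4a,5,6,7,8-octahydronaphthalene-1-carboxylate | O=C1CCCC2=C(C(=O)OC)CCC[C@]12C
F4 | step 3 | methyl (4aS)-5,5-(ethylenedioxy)-4a-methyl-2,3,4,4a,5,6,7,8-octahydronaphthalene-1-carboxylate | O1CCOC12CCCC3=C(C(=O)OC)CCC[C@]23C
F5 | step 3 | methyl (1S,4aS,8aR)-5,5-(ethylenedioxy)-1,4a-dimethyldecahydronaphthalene-1-carboxylate | O1CCOC12CCC[C@H]3[C@@](C)(C(=O)OC)CCC[C@]23C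
F6 | step 4 | methyl (1S,4aS,8aR)-8a-(2-methoxy-2-oxoacetoxy)-1,4a-dimethyl-5-oxodecahydronaphthalene-1-carboxylate | O=C1CCC[C@]2(OC(=O)C(=O)OC)[C@@](C)(C(=O)OC)CCC[C@]12C
F7 | step 10 | (E)-tert-butyl[(5-iodo-3-methylpent-2-en-1-yl)oxy]dimethylsilane | CC(C)(C)[Si](C)(C)OC/C=C(\C)CCI
F8 | step 10 | methyl (1S,4aS,8aR)-5-[(E)-5-(tert-butyldimethylsilyloxy)-3-methylpent-3-en-1-yl]-5-hydroxy-1,4a,6-trimethyldecahydronaphthalene-1-carboxylate | CC(C)(C)[Si](C)(C)OC/C=C(\C)CCC1(O)C(C)CC[C@H]2[C@@](C)(C(=O)OC)CCC[C@]12C
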